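## Retrosynthetic overview

1. Target ⇐ desilylation/saponification of the protected chromene ester 16; the C3=C4 alkene ⇐ DDQ dehydrogenation of chroman 15.
2. Pyran ring (the only ring made) ⇐ intramolecular Pd C–O coupling of a tertiary alcohol onto an aryl bromide, after a B-alkyl Suzuki coupling of the vinyl group with aryl iodide 13.
3. C2 stereocentre ⇐ the carbinol carbon of (S)-linalool, whose C–O bond is never broken.
4. Side chain ⇐ Still–Gennari Z-olefination (C7'=C8') of aldehyde 5 with phosphonate 8; 5 ⇐ (S)-linalool by E-selective SeO2 oxidation, bromination and a two-carbon aza-enolate homologation.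
5. Arene 13 ⇐ 2-bromo-1-iodo-3-methylbenzene by meta C–H borylation/oxidation, then silylation.

Assumption: (S)-(+)-linalool (coriandrol) and 2-bromo-1-iodo-3-methylbenzene are purchased, the former in high ee (checked by chiral GC). Simple reagents are named with SMILES in each step and not numbered.

## Route

**Step 1**
Reactants: 1, (S)-(+)-linalool
Product: 2, (2E,6S)-2,6-dimethylocta-2,7-diene-1,6-diol
Conditions: SeO2 (0.5 eq), t-BuOOH, salicylic acid (cat.), CH2Cl2, rt; then NaBH4, MeOH, 0 °C
Reagents that add atoms: SeO2, O=[Se]=O (allylic O; recycled by t-BuOOH, CC(C)(C)OO)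
Why: Sharpless–Umbreit SeO2 allylic oxidation (ene/[2,3] shift) hits the E-methyl of the only trisubstituted alkene; the vinyl group has no allylic H and the carbinol centre is untouched; NaBH4 returns any over-oxidised enal.

**Step 2**
Reactants: 2
Product: 3, (3S,6E)-8-bromo-3,7-dimethylocta-1,6-dien-3-ol
Conditions: MsCl, Et3N, THF, −40 °C; then LiBr, −40 → 0 °C
Reagents that add atoms: LiBr, [Li+].[Br-]
Why: Only the primary allylic OH is mesylated at −40 °C (the tertiary OH is inert), and SN2 displacement by bromide proceeds without allylic transposition.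

**Step 3**
Reactants: 3; 4, N-tert-butylethanimine (acetaldehyde tert-butylimine)
Product: 5, (4E,8S)-8-hydroxy-4,8-dimethyldeca-4,9-dienal
Conditions: 4, LDA (3 eq), THF, −78 °C; add 3, −78 → −20 °C; then AcOH/NaOAc buffer (pH 4.5), rt
Reagents that add atoms: 4, CC=NC(C)(C)C (CH2–CH= unit); water, O (aldehyde O on hydrolysis)
Why: Metalated-imine (aza-enolate) alkylation, SN2 at the primary allylic bromide (one extra equivalent is consumed by the OH); buffered hydrolysis releases the aldehyde without ionising the tertiary allylic alcohol.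

**Step 4**
Reactants: 6, methyl bis(2,2,2-trifluoroethyl)phosphonoacetate; 7, 5-bromo-2-methylpent-2-ene
Product: 8, methyl 2-[bis(2,2,2-trifluoroethoxy)phosphoryl]-6-methylhept-5-enoate
Conditions: NaH, DMF, 0 °C → rt; then 7, NaI (cat.), 50 °C
Reagents that add atoms: none beyond 6 and 7
Why: C-alkylation of the stabilised phosphonoacetate anion with a primary (homoallylic) halide.

**Step 5**
Reactants: 5; 8
Product: 9, methyl (2Z,6E,10S)-10-hydroxy-6,10-dimethyl-2-(4-methylpent-3-en-1-yl)dodeca-2,6,11-trienoate
Conditions: 8, KHMDS, 18-crown-6, THF, −78 °C; then 5, −78 °C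
Reagents that add atoms: none beyond 8
Why: Still–Gennari olefination with an α-alkyl bis(trifluoroethyl)phosphonate gives the kinetic Z-trisubstituted enoate (CO2Me cis to the aldehyde-derived chain); the phosphonate anion does not deprotonate the tertiary OH.

**Step 6**
Reactants: 10, 2-bromo-1-iodo-3-methylbenzene
Product: 11, 4-bromo-3-iodo-5-methylphenol
Conditions: [Ir(OMe)(cod)]2 (cat.), dtbpy, B2pin2, THF, 80 °C; then aq. H2O2, NaOH, 0 °C (one pot)
Reagents that add atoms: hydrogen peroxide, OO (phenol O)
Why: Sterically controlled Ir-catalysed C–H borylation occurs at C5, the only C–H with no ortho substituent, and the boronate is oxidised to the phenol; both C–I and C–Br are tolerated.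

**Step 7**
Reactants: 11; 12, triisopropylsilyl chloride
Product: 13, (4-bromo-3-iodo-5-methylphenoxy)triisopropylsilane
Conditions: TIPSCl, imidazole, DMF, rt
Reagents that add atoms: 12, CC(C)[Si](Cl)(C(C)C)C(C)C
Why: Standard phenol silylation; the TIPS aryl ether withstands the basic Pd steps and DDQ.

**Step 8**
Reactants: 9; 13
Product: 14, methyl (2Z,6E,10S)-12-[2-bromo-3-methyl-5-(triisopropylsilyloxy)phenyl]-10-hydroxy-6,10-dimethyl-2-(4-methylpent-3-en-1-yl)dodeca-2,6-dienoate
Conditions: 9-BBN (2.2 eq), THF, 0 °C → rt; then 13, PdCl2(dppf) (5 mol%), aq. K3PO4, DMF, rt → 40 °C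
Reagents that add atoms: none (9-BBN delivers only H)
Why: 9-BBN hydroborates only the monosubstituted vinyl group (anti-Markovnikov; trisubstituted alkenes and the enoate are inert), and B-alkyl Suzuki–Miyaura coupling occurs at C–I in preference to the hindered C–Br.

**Step 9**
Reactants: 14
Product: 15, methyl (2Z,6E)-9-[(2S)-2,8-dimethyl-6-(triisopropylsilyloxy)-3,4-dihydro-2H-chromen-2-yl]-6-methyl-2-(4-methylpent-3-en-1-yl)nona-2,6-dienoate
Conditions: Pd(OAc)2 (5 mol%), 2-(di-tert-butylphosphino)-1,1'-binaphthyl (6 mol%), Cs2CO3, toluene, 80 °C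
Reagents that add atoms: none
Why: Buchwald-type intramolecular Pd-catalysed aryl C–O etherification, which works well for tertiary alkoxides (no β-H); the new bond is O–aryl, so the carbinol centre is retained as (2S).

**Step 10**
Reactants: 15
Product: 16, methyl (2Z,6E)-9-[(2S)-2,8-dimethyl-6-(triisopropylsilyloxy)-2H-chromen-2-yl]-6-methyl-2-(4-methylpent-3-en-1-yl)nona-2,6-dienoate
Conditions: DDQ (1.3 eq), dry benzene (or dioxane), 80 °C, dark
Reagents that add atoms: none
Why: DDQ dehydrogenation: hydride abstraction from benzylic C4 (cation stabilised by the ring oxygen), then loss of H-3, gives the 2H-chromene; C2 is quaternary and unaffected, and isolated alkenes and the enoate are inert.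

**Step 11**
Reactants: 16
Product: 17, (S)-sargachromenol
Conditions: TBAF, THF, 0 °C; then LiOH, THF/MeOH/H2O, 45 °C, Ar, dark; aq. citric acid work-up
Reagents that add atoms: LiOH, [Li+].[OH-] (one carboxyl O)
Why: Fluoride cleaves the aryl silyl ether and hydroxide saponifies the methyl ester; mild degassed conditions and a weak-acid work-up preserve the Z-enoate, the chromene and the phenol.

## Compound list

1 | (S)-(+)-linalool | CC(C)=CCC[C@](C)(O)C=C | starting material
2 | (2E,6S)-2,6-dimethylocta-2,7-diene-1,6-diol | OC/C(C)=C/CC[C@](C)(O)C=C | intermediate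
3 | (3S,6E)-8-bromo-3,7-dimethylocta-1,6-dien-3-ol | BrC/C(C)=C/CC[C@](C)(O)C=C | intermediate
4 | N-tert-butylethanimine | CC=NC(C)(C)C | starting material
5 | (4E,8S)-8-hydroxy-4,8-dimethyldeca-4,9-dienal | O=CCC/C(C)=C/CC[C@](C)(O)C=C | intermediate
6 | methyl bis(2,2,2-trifluoroethyl)phosphonoacetate | COC(=O)CP(=O)(OCC(F)(F)F)OCC(F)(F)F | starting material
7 | 5-bromo-2-methylpent-2-ene | CC(C)=CCCBr | starting material
8 | methyl 2-[bis(2,2,2-trifluoroethoxy)phosphoryl]-6-methylhept-5-enoate | COC(=O)C(CCC=C(C)C)P(=O)(OCC(F)(F)F)OCC(F)(F)F | intermediate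
9 | methyl (2Z,6E,10S)-10-hydroxy-6,10-dimethyl-2-(4-methylpent-3-en-1-yl)dodeca-2,6,11-trienoate | CC(C)=CCC/C(=C/CC/C(C)=C/CC[C@](C)(O)C=C)C(=O)OC | intermediate
10 | 2-bromo-1-iodo-3-methylbenzene | Cc1cccc(I)c1Br | starting material
11 | 4-bromo-3-iodo-5-methylphenol | Cc1cc(O)cc(I)c1Br | intermediate
12 | triisopropylsilyl chloride | CC(C)[Si](Cl)(C(C)C)C(C)C | starting material
13 | (4-bromo-3-iodo-5-methylphenoxy)triisopropylsilane | Cc1cc(O[Si](C(C)C)(C(C)C)C(C)C)cc(I)c1Br | intermediate
14 | methyl (2Z,6E,10S)-12-[2-bromo-3-methyl-5-(triisopropylsilyloxy)phenyl]-10-hydroxy-6,10-dimethyl-2-(4-methylpent-3-en-1-yl)dodeca-2,6-dienoate | CC(C)=CCC/C(=C/CC/C(C)=C/CC[C@](C)(O)CCc1cc(O[Si](C(C)C)(C(C)C)C(C)C)cc(C)c1Br)C(=O)OC | intermediate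
15 | methyl (2Z,6E)-9-[(2S)-2,8-dimethyl-6-(triisopropylsilyloxy)chroman-2-yl]-6-methyl-2-(4-methylpent-3-en-1-yl)nona-2,6-dienoate | CC(C)=CCC/C(=C/CC/C(C)=C/CC[C@@]1(C)CCc2cc(O[Si](C(C)C)(C(C)C)C(C)C)cc(C)c2O1)C(=O)OC | intermediate
16 | methyl (2Z,6E)-9-[(2S)-2,8-dimethyl-6-(triisopropylsilyloxy)-2H-chromen-2-yl]-6-methyl-2-(4-methylpent-3-en-1-yl)nona-2,6-dienoate | CC(C)=CCC/C(=C/CC/C(C)=C/CC[C@@]1(C)C=Cc2cc(O[Si](C(C)C)(C(C)C)C(C)C)cc(C)c2O1)C(=O)OC | intermediate
17 | (S)-sargachromenol, (2Z,6E)-9-[(2S)-6-hydroxy-2,8-dimethyl-2H-chromen-2-yl]-6-methyl-2-(4-methylpent-3-en-1-yl)nona-2,6-dienoic acid | CC(C)=CCC/C(=C/CC/C(C)=C/CC[C@@]1(C)C=Cc2cc(O)cc(C)c2O1)C(=O)O | target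

## Step count and risks

Total steps: 11. Longest linear sequence: 8 (steps 1, 2, 3, 5, 8, 9, 10, 11 from (S)-linalool).

Steps most likely to fail:

1. **Step 10, DDQ dehydrogenation of the O-silyl chroman.** Risks are sluggish reaction, oxidation at the 8-methyl, and thermal or photochemical ring-opening of the chromene, which would erode ee. Fallback: install C3=C4 before ring closure. Sonogashira-couple 13 with the ethynyl-carbinol analogue of 9 (made by Sharpless epoxidation, epoxy chloride, then n-BuLi), semihydrogenate with Lindlar catalyst to the Z-styrene, and close the C–O bond to give the chromene directly.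
2. **Step 9, Pd C–O coupling at a di-ortho-substituted, electron-rich aryl bromide.** Risks are hydrodebromination or no ring closure. Fallback: a tocopherol-quinone-type closure. Use a 2,5-dimethoxy-3-methyl aryl iodide in step 8, oxidise with CAN to the quinone, and cyclise reductively through the quinone hemiketal. This keeps the carbinol C–O bond and gives the free 6-hydroxychroman.
3. **Step 8, hydroboration/B-alkyl Suzuki on a free tertiary allylic alcohol.** Risks are a chelated borinate that transmetalates slowly, or loss of I/Br selectivity. Fallback: Heck arylation of the vinyl carbinol 9 with 13 to the E-styrene, then chemoselective diimide reduction of that disubstituted alkene to give 14.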